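I began with the easy step, a balance of the free enzyme, the reagent charged in the smaller amount: 0.00630 mM against 0.010 M of starting material.

| flask | starting material | gas | free enzyme | temperature | remark | time |
|---|---|---|---|---|---|---|
| Saturday's | 0.010 M | 0.48 mM (held) | 0.063 mol% | 20 °C | the very flask that is asked about, followed so far |  |
| Friday's | 0.010 M | 0.48 mM (held) | 0.063 mol% | 26 °C | run made earlier |  |
| flask | 0.010 M | 0.48 mM (held) | 0.063 mol% | 20 °C |  | 6.0 h |

- Saturday's (time / min: target / %, starting material / %): 30.0: 47.1, 52.9; 60.0: 60.0, 39.7; 150: 66.7, 32.9; 360: 67.2, 33.3
- Friday's (time / min: target / %, starting material / %): 30.0: 20.1, 80.6; 60.0: 19.5, 80.1; 150: 20.0, 80.8; 360: 19.7, 80.1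

(readings scatter by 0.3 percentage points)

- at the start none of second substrate is dissolved
- what is added takes up no volume worth counting
- steps that have been proposed: free enzyme -> unfolded enzyme; starting material + free enzyme <-> first complex; first complex <-> loaded enzyme + first product; second substrate + loaded enzyme <-> second complex; second complex -> free enzyme + target; gas <-> second substrate

- cedar: at 6.0 h raise the temperature by 15 K, then wait 12 h
- ash: at 6.0 h add free enzyme, 100% of the amount charged, then wait 12 h
- maple: at 6.0 h take out 90% of the first product then present, then wait 12 h
- birch: change nothing and wait 12 h more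

* target, in percent of the starting material first charged, at 6.0 h
* which option adds most target ("none" when 2 percentage points or less is all one gets) (cedar / ash / maple / birch / none)
* target present, in percent of the starting material first charged, after cedar
* target present, in percent of the starting material first charged, after birch

Note for the bench. Each reading carried a scatter of 0.3 percentage points. Among the proposed steps, free enzyme leaves the round by a one-way step to unfolded enzyme. I assumed that it unfolded first-order while c(starting material) fell pseudo-first-order, so Saturday's flask gave 175 mM⁻¹ for the reach, the logarithm of charged over final c(starting material), divided by the c(free enzyme) charged. On that assumption the readings at 30.0 min and 60.0 min gave enzyme half-lives of 24.0 min and 22.7 min. So I reckoned 0.00168% of the free enzyme left at 6.0 h, with target near 67.2%.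

With 0.00168% of the free enzyme reckoned left, I expected no gain above the margin from waiting, warming or taking out first product. I took a fresh charge to bring the same reach again, so I expected 22 points from ash, more than the margin. What to watch is the level where c(starting material) stops.

The forecast gave 67% (66.6% to 67.4%), ash as the best option, 67.1% after cedar and 67.1% after birch, on these grounds: “heat cannot revive dead enzyme”.

The flask gave 66.8%, then 66.8% after cedar and 66.8% after birch, and ash added 22 points.

    free enzyme → unfolded enzyme (k = 5.65 × 10⁻⁴ s⁻¹, Ea = 273 kJ mol⁻¹)
    starting material + free enzyme ⇌ first complex (K = 23.1 M⁻¹, k = 6180 M⁻¹ s⁻¹, Ea = 35.0 kJ mol⁻¹, ΔH = 17.0 kJ mol⁻¹)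
    first complex ⇌ loaded enzyme + first product (K = 0.290 M, k = 4.36 s⁻¹, Ea = 60.0 kJ mol⁻¹, ΔH = −32.0 kJ mol⁻¹)
    second substrate + loaded enzyme ⇌ second complex (K = 53000 M⁻¹, k = 1.26 × 10⁵ M⁻¹ s⁻¹, Ea = 16.0 kJ mol⁻¹, ΔH = −8.00 kJ mol⁻¹)
    second complex → free enzyme + target (k = 44.1 s⁻¹, Ea = 68.0 kJ mol⁻¹)
    gas ⇌ second substrate, rate k6*(csat - [second substrate]) (kL = 0.0922 s⁻¹)
    (constants at 20 °C)

The neighbouring flask took 0.017 M of starting material at the same loading, so 0.0107 mM of free enzyme. The reach put its final starting material at 15.4% of its charge. At 360 min that flask held 15.4% starting material and 84.6% target.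

The runs come from a simulation for substances that don't exist; scatter was added.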